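The readings were generated by integration with constants of no real substance.

Reacted over unreacted must reach 9.00 in the flask at 15 min.

- larch: electrophile 1 M; nucleophile 0.97 M; run made earlier
- flask: electrophile 1.0 M; time 15 min

larch run (percent of the electrophile charged)

| time / min | product / % |
|---|---|
| 0.833 | 13 |
| 1.50 | 16 |
| 2.50 | 23 |
| 3.00 | 29 |

(standard deviation of a reading: 1.5 percentage points)

- the concentration of nucleophile at which the part of the electrophile that has reacted at 15 min is just 90 %, in M

- the amount of nucleophile is what is sought; it is there from the start

1. Zero of the scale: equal charges. If the rate follows electrophile times nucleophile, which is assumed here, reacted over unreacted grows in step with time. The larch run, with 0.970 of a charge of nucleophile, lies close to this case.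

2. Its latest reading, 29 % at 3.00 min, gives a ratio of 0.408. Scaled to 15 min, this becomes 2.04, give or take 0.149. Call this the clock: the reacted-over-unreacted ratio that equal charges reach at the asked time.

3. Equal charges in the flask would end at 67.1 %, short of 90 %, so nucleophile must be in excess, with electrophile the limiting reagent.

4. With b charges of nucleophile and part X reacted, the clock demanded is ln[(b − X)/(b(1 − X))]/(b − 1). For 90 %, b = 1.50 demands 2.77 and b = 2 demands 1.70.

5. A straight line between them, reckoned here, puts the clock at b = 1.84, or 1.84 M. Yet that charge demands 1.94, below the clock, so the line is the weak link.

The forecast gives less, 1.78 M, a charge that demands 2.05, close to the clock; it warns that “the order in nucleophile is untested”.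

The flask gives 1.95 M, and the forecast stands within its margin.

    electrophile ⇌ dormant form (K = 0.470, k = 0.00180 s⁻¹)
    acid set free → by-product carried off (k = 0.0370 s⁻¹)
    electrophile + nucleophile → acid set free + product (k = 0.00300 L mol⁻¹ s⁻¹)
    nucleophile + acid set free ⇌ protonated nucleophile, settled at all times (K = 31.0 L mol⁻¹)

At that charge the demanded clock is 1.78, below the reading. Acid set free has a half-life of 0.31 min on its path to by-product carried off, shorter than the 2.27 min by which half of the turnover to product is done. Yet that path has 44 % of its turnover behind it at 7.50 min, while the step to product has 39 % at 1.50 min. With twice the electrophile, the charges return to b = 0.974, the doubled clock 3.55 gives 78.0 %, and that flask shows 78.3 %.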